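The flavonol is traced back to a flav-3-ene whose ring C is cut at C4–C4a and O1–C2, which leads to an aryl 1-arylpropargyl ether. Heating that ether sets off a propargyl Claisen shift, a hydrogen shift and an oxa-6π closure, so one operation makes both bonds and ring C. The step exploits ring A: of the two carbons flanking C8a, C8 carries a methoxy group, so only C4a can receive the C2–C3–C4 unit from O1. The precursor joins 5-(benzyloxy)-2,3-dimethoxyphenol to a ring B ethynyl carbinol; all three future phenols are benzyl ethers, removed together at the end.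

Key step: step 8

Remark: the target is achiral, so every chiral intermediate is carried as a racemate; where a SMILES shows stereo marks, one enantiomer of the racemate is drawn.

Remark: the hydroxyl already present in 5 must become O1 and the formyl carbon must be replaced by the C5 oxygen. It is therefore masked as a pivalate during the oxidation. Benzylating 5 first would give 3-(benzyloxy)-4,5-dimethoxyphenol, which has two free ortho positions and the wrong oxygenation pattern.

Step 1
Reactants: 1 2,4-dihydroxy-5-methoxybenzaldehyde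
Product: 2 2,4-bis(benzyloxy)-5-methoxybenzaldehyde
Conditions: BnBr (2.4 equiv), K2CO3, DMF, 60 °C
Reagents that add atoms: benzyl bromide, BrCc1ccccc1
Why: Williamson ether synthesis: both phenoxides, including the one hydrogen-bonded to the formyl group, should be benzylated in warm DMF, and the aldehyde is inert to carbonate.

Step 2
Reactants: 2 2,4-bis(benzyloxy)-5-methoxybenzaldehyde; 3 ethynylmagnesium bromide
Product: 4 racemic 1-[2,4-bis(benzyloxy)-5-methoxyphenyl]prop-2-yn-1-ol
Conditions: HC≡CMgBr (0.5 M in THF), THF, 0 °C; aq. NH4Cl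
Reagents that add atoms: ethynylmagnesium bromide, C#C[Mg]Br
Why: Grignard 1,2-addition of the alkynyl nucleophile to the aldehyde should give the propargylic carbinol; no chiral element is present, so the new centre forms racemic, which is acceptable because it later becomes the sp2 carbon C2.

Step 3
Reactants: 5 3-hydroxy-4,5-dimethoxybenzaldehyde
Product: 6 5-formyl-2,3-dimethoxyphenyl 2,2-dimethylpropanoate (pivalate)
Conditions: PivCl, Et3N, DMAP (cat.), CH2Cl2, 0 °C to rt
Reagents that add atoms: pivaloyl chloride, CC(C)(C)C(Cl)=O
Why: O-acylation of the phenol (DMAP-catalysed esterification) masks the oxygen destined to become O1 as a hindered ester that tolerates peracid and carbonate and is orthogonal to a benzyl ether.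

Step 4
Reactants: 6 5-formyl-2,3-dimethoxyphenyl 2,2-dimethylpropanoate
Product: 8 5-hydroxy-2,3-dimethoxyphenyl 2,2-dimethylpropanoate, via aryl formate 7 (not isolated)
Conditions: mCPBA, CH2Cl2, 0 °C to rt; aq. NaHCO3 wash; then Et3N (cat.), MeOH, rt
Reagents that add atoms: 3-chloroperoxybenzoic acid (mCPBA), OOC(=O)c1cccc(Cl)c1
Why: Baeyer–Villiger oxidation of an aryl aldehyde whose ring carbon is para to a methoxy group should proceed by aryl migration to the formate, and the formate, far more labile than the hindered pivalate, should be methanolysed selectively by Et3N in MeOH.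

Step 5
Reactants: 8 5-hydroxy-2,3-dimethoxyphenyl 2,2-dimethylpropanoate
Product: 9 5-(benzyloxy)-2,3-dimethoxyphenyl 2,2-dimethylpropanoate
Conditions: BnBr, K2CO3, acetone, reflux
Reagents that add atoms: benzyl bromide, BrCc1ccccc1
Why: Williamson ether synthesis on the only free phenol; the aryl pivalate should survive anhydrous K2CO3 in acetone.

Step 6
Reactants: 9 5-(benzyloxy)-2,3-dimethoxyphenyl 2,2-dimethylpropanoate
Product: 10 5-(benzyloxy)-2,3-dimethoxyphenol
Conditions: NaOMe, MeOH, 50 °C; then dilute HCl to pH 6
Reagents that add atoms: none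
Why: Base-mediated transesterification (methanolysis) of the aryl ester should release the phenoxide as a good leaving group, while the benzyl and methyl ethers are inert.

Step 7
Reactants: 4 racemic 1-[2,4-bis(benzyloxy)-5-methoxyphenyl]prop-2-yn-1-ol; 10 5-(benzyloxy)-2,3-dimethoxyphenol
Product: 11 racemic 1-[5-(benzyloxy)-2,3-dimethoxyphenoxy]-1-[2,4-bis(benzyloxy)-5-methoxyphenyl]prop-2-yne
Conditions: PPh3, DIAD (added last, slowly), THF, 0 °C to rt
Reagents that add atoms: none
Why: Mitsunobu etherification: the secondary propargylic carbinol is activated as its alkoxyphosphonium salt and displaced at carbon by the phenoxide of 10, which is acidic enough for the betaine, giving the aryl ether with the propargylic centre still racemic.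

Step 8
Reactants: 11 racemic 1-[5-(benzyloxy)-2,3-dimethoxyphenoxy]-1-[2,4-bis(benzyloxy)-5-methoxyphenyl]prop-2-yne
Product: 15 racemic 5-(benzyloxy)-2-[2,4-bis(benzyloxy)-5-methoxyphenyl]-7,8-dimethoxy-2H-chromene, via allenyl dienone 12 (not isolated), via allenylphenol 13 (not isolated), via ortho-quinone methide 14 (not isolated)
Conditions: PhNEt2 (degassed, distilled from KOH), 190 °C, Ar, base-washed glassware; solvent removed in vacuo
Reagents that add atoms: none
Why: On heating, the ether should undergo a [3,3] sigmatropic (propargyl Claisen) shift that breaks O1–C2 and bonds the alkyne terminus, the future C4, to C4a, giving allenyl dienone 12, which enolises to allenylphenol 13. A 1,5-hydrogen shift from the phenolic oxygen to the central allene carbon then gives ortho-quinone methide 14, and a thermally allowed disrotatory oxa-6π electrocyclisation re-forms O1–C2 and closes the six-membered pyran ring C. The closest known reaction type is the thermal rearrangement of aryl propargyl ethers to 2H-chromenes in N,N-diethylaniline, which also covers 1-aryl-substituted ethers leading to flav-3-enes. C2 is the only stereocentre formed and nothing chiral is present, so it arises racemic, which is harmless because it becomes sp2 in the flavonol. The step needs ortho regioselectivity, secured because C8 of ring A bears a methoxy group and only C4a carries hydrogen (a shift to C8 gives a dienone that cannot enolise and can revert). It also needs the concerted path to outrun heterolysis of the donor-activated benzylic C–O bond, which the basic, weakly polar amine solvent and the exclusion of acid should favour.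

Step 9
Reactants: 15 racemic 5-(benzyloxy)-2-[2,4-bis(benzyloxy)-5-methoxyphenyl]-7,8-dimethoxy-2H-chromene
Product: 16 racemic (2R,3S,4S)-5-(benzyloxy)-2-[2,4-bis(benzyloxy)-5-methoxyphenyl]-7,8-dimethoxy-3,4-dihydro-2H-chromene-3,4-diol (2,3-trans-3,4-cis)
Conditions: OsO4 (cat.), NMO, acetone/H2O, rt
Reagents that add atoms: N-methylmorpholine N-oxide, C[N+]1([O-])CCOCC1; water, O; osmium tetroxide (catalytic oxygen carrier), O=[Os](=O)(=O)=O
Why: Catalytic syn-dihydroxylation with OsO4 and NMO: the osmium reagent should add to the face of C3=C4 opposite the C2 aryl group, so both hydroxyls are cis to each other and trans to the aryl group (substrate control, racemic), and all three centres are erased in the next step.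

Step 10
Reactants: 16 racemic (2R,3S,4S)-5-(benzyloxy)-2-[2,4-bis(benzyloxy)-5-methoxyphenyl]-7,8-dimethoxy-3,4-dihydro-2H-chromene-3,4-diol
Product: 18 5-(benzyloxy)-2-[2,4-bis(benzyloxy)-5-methoxyphenyl]-3-hydroxy-7,8-dimethoxy-4H-chromen-4-one, via flavan-3,4-dione 17 (not isolated)
Conditions: (COCl)2, DMSO, CH2Cl2, −78 °C; Et3N, −78 °C to rt
Reagents that add atoms: none
Why: Swern oxidation should convert both secondary carbinols of the vicinal diol to ketones without C–C cleavage, and the resulting dione, whose C2–H is benzylic, next to oxygen and alpha to C3=O, should enolise during the Et3N stage to the aromatic 3-hydroxy-4-pyranone.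

Step 11
Reactants: 18 5-(benzyloxy)-2-[2,4-bis(benzyloxy)-5-methoxyphenyl]-3-hydroxy-7,8-dimethoxy-4H-chromen-4-one
Product: 19 2-(2,4-dihydroxy-5-methoxyphenyl)-3,5-dihydroxy-7,8-dimethoxy-4H-chromen-4-one (CNP0319239.0)
Conditions: H2 (1 atm), 10% Pd/C, EtOAc/MeOH, rt
Reagents that add atoms: none
Why: Catalytic hydrogenolysis of the three aryl benzyl ethers over Pd/C under neutral conditions should leave the methyl ethers and the conjugated C2=C3 bond of the flavonol untouched.

Compound list
1 | 2,4-dihydroxy-5-methoxybenzaldehyde | COc1cc(C=O)c(O)cc1O | starting material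
2 | 2,4-bis(benzyloxy)-5-methoxybenzaldehyde | COc1cc(C=O)c(OCc2ccccc2)cc1OCc1ccccc1 | intermediate
3 | ethynylmagnesium bromide | C#C[Mg]Br | starting material
4 | racemic 1-[2,4-bis(benzyloxy)-5-methoxyphenyl]prop-2-yn-1-ol | C#CC(O)c1cc(OC)c(OCc2ccccc2)cc1OCc1ccccc1 | intermediate
5 | 3-hydroxy-4,5-dimethoxybenzaldehyde | COc1cc(C=O)cc(O)c1OC | starting material
6 | 5-formyl-2,3-dimethoxyphenyl 2,2-dimethylpropanoate | COc1cc(C=O)cc(OC(=O)C(C)(C)C)c1OC | intermediate
7 | 5-(formyloxy)-2,3-dimethoxyphenyl 2,2-dimethylpropanoate (not isolated) | COc1cc(OC=O)cc(OC(=O)C(C)(C)C)c1OC | intermediate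
8 | 5-hydroxy-2,3-dimethoxyphenyl 2,2-dimethylpropanoate | COc1cc(O)cc(OC(=O)C(C)(C)C)c1OC | intermediate
9 | 5-(benzyloxy)-2,3-dimethoxyphenyl 2,2-dimethylpropanoate | COc1cc(OCc2ccccc2)cc(OC(=O)C(C)(C)C)c1OC | intermediate
10 | 5-(benzyloxy)-2,3-dimethoxyphenol | COc1cc(OCc2ccccc2)cc(O)c1OC | intermediate
11 | racemic 1-[5-(benzyloxy)-2,3-dimethoxyphenoxy]-1-[2,4-bis(benzyloxy)-5-methoxyphenyl]prop-2-yne | C#CC(Oc1cc(OCc2ccccc2)cc(OC)c1OC)c1cc(OC)c(OCc2ccccc2)cc1OCc1ccccc1 | intermediate
12 | 5-(benzyloxy)-6-{3-[2,4-bis(benzyloxy)-5-methoxyphenyl]propa-1,2-dien-1-yl}-2,3-dimethoxycyclohexa-2,4-dien-1-one (stereoisomer mixture, not isolated) | O=C1C(OC)=C(OC)C=C(OCc2ccccc2)C1C=C=Cc1cc(OC)c(OCc2ccccc2)cc1OCc1ccccc1 | intermediate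
13 | 3-(benzyloxy)-2-{3-[2,4-bis(benzyloxy)-5-methoxyphenyl]propa-1,2-dien-1-yl}-5,6-dimethoxyphenol (racemic allene, not isolated) | Oc1c(OC)c(OC)cc(OCc2ccccc2)c1C=C=Cc1cc(OC)c(OCc2ccccc2)cc1OCc1ccccc1 | intermediate
14 | (2Z)-3-(benzyloxy)-2-{3-[2,4-bis(benzyloxy)-5-methoxyphenyl]prop-2-en-1-ylidene}-5,6-dimethoxycyclohexa-3,5-dien-1-one (side-chain C2=C3 geometry not defined, not isolated) | O=C1C(OC)=C(OC)C=C(OCc2ccccc2)/C1=C/C=Cc1cc(OC)c(OCc2ccccc2)cc1OCc1ccccc1 | intermediate
15 | racemic 5-(benzyloxy)-2-[2,4-bis(benzyloxy)-5-methoxyphenyl]-7,8-dimethoxy-2H-chromene | COc1cc(C2C=Cc3c(OCc4ccccc4)cc(OC)c(OC)c3O2)c(OCc2ccccc2)cc1OCc1ccccc1 | intermediate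
16 | racemic (2R,3S,4S)-5-(benzyloxy)-2-[2,4-bis(benzyloxy)-5-methoxyphenyl]-7,8-dimethoxy-3,4-dihydro-2H-chromene-3,4-diol | COc1cc([C@H]2Oc3c(OC)c(OC)cc(OCc4ccccc4)c3[C@H](O)[C@@H]2O)c(OCc2ccccc2)cc1OCc1ccccc1 | intermediate
17 | racemic 5-(benzyloxy)-2-[2,4-bis(benzyloxy)-5-methoxyphenyl]-7,8-dimethoxy-2H-chromene-3,4-dione (not isolated) | COc1cc(C2Oc3c(OC)c(OC)cc(OCc4ccccc4)c3C(=O)C2=O)c(OCc2ccccc2)cc1OCc1ccccc1 | intermediate
18 | 5-(benzyloxy)-2-[2,4-bis(benzyloxy)-5-methoxyphenyl]-3-hydroxy-7,8-dimethoxy-4H-chromen-4-one | COc1cc(-c2oc3c(OC)c(OC)cc(OCc4ccccc4)c3c(=O)c2O)c(OCc2ccccc2)cc1OCc1ccccc1 | intermediate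
19 | 2-(2,4-dihydroxy-5-methoxyphenyl)-3,5-dihydroxy-7,8-dimethoxy-4H-chromen-4-one | COc1cc(-c2oc3c(OC)c(OC)cc(O)c3c(=O)c2O)c(O)cc1O | target

Total step count: 11. Longest linear sequence: 9 steps (steps 3 to 11, from 5 to 19).

Steps most likely to fail

Step 8. Heterolysis of the propargylic C–O bond, which the ortho and para benzyloxy groups of ring B activate, may compete with the sigmatropic shift and lead to recombination at carbon. A shift to the methoxy-bearing C8 followed by intramolecular cycloaddition of the allene, or thermal oligomerisation of the quinone methide, may also drain material. The fallback sets out from 11 and replaces the pericyclic cascade by π-acid catalysis with a cationic monovalent gold complex (Ph3PAuNTf2, CH2Cl2, room temperature). The gold-activated alkyne terminus is attacked by C4a of ring A in a 6-endo-dig hydroarylation and protodeauration follows. Only C4–C4a is formed, O1–C2 is never broken, and no heating is needed. The fallback comes back to the route at 15 and no new compound arises (F0).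

Step 7. The alkoxyphosphonium intermediate of the electron-rich carbinol may ionise, and the ion pair may then alkylate the phenol at a ring carbon or at the alkyne terminus, or conversion may stall. The fallback sets out from 4, which with ClCO2Me and pyridine should give racemic 1-[2,4-bis(benzyloxy)-5-methoxyphenyl]prop-2-yn-1-yl methyl carbonate F1. Copper-catalysed propargylic etherification of F1 with phenol 10 (CuCl2 as precatalyst, divalent copper, DBU, MeCN, 0 °C) should then give the ether. This is the established way of O-propargylating electron-rich phenols, and it runs through a copper acetylide and allenylidene that accepts the phenoxide at the propargylic carbon. The fallback comes back to the route at 11.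

Step 10. The activated C4 alkoxysulfonium ion, benzylic to the electron-rich ring A, may ionise and lead to substitution or elimination. The enolic hydroxyl of the product may also be methylthiomethylated by excess activated DMSO. The fallback sets out from 16 and divides the oxidation in two. MnO2 in CH2Cl2 should oxidise only the benzylic C4 carbinol and give racemic (2R,3R)-5-(benzyloxy)-2-[2,4-bis(benzyloxy)-5-methoxyphenyl]-3-hydroxy-7,8-dimethoxy-2,3-dihydro-4H-chromen-4-one F2, the trans-dihydroflavonol. F2 is then dehydrogenated with iodine and KOAc in warm acetic acid, the classical conversion of dihydroflavonols into flavonols. The fallback comes back to the route at 18.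

Further compounds
F0 | step 8 | none | none
F1 | step 7 | racemic 1-[2,4-bis(benzyloxy)-5-methoxyphenyl]prop-2-yn-1-yl methyl carbonate | C#CC(OC(=O)OC)c1cc(OC)c(OCc2ccccc2)cc1OCc1ccccc1
F2 | step 10 | racemic (2R,3R)-5-(benzyloxy)-2-[2,4-bis(benzyloxy)-5-methoxyphenyl]-3-hydroxy-7,8-dimethoxy-2,3-dihydro-4H-chromen-4-one | COc1cc([C@H]2Oc3c(OC)c(OC)cc(OCc4ccccc4)c3C(=O)[C@@H]2O)c(OCc2ccccc2)cc1OCc1ccccc1
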